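We had to decide whether a slow addition was worth a pump, or whether this flask could be charged together at the start and left for 40 min.

| flask | starting material | partner | second reagent | third reagent | remark | time |
|---|---|---|---|---|---|---|
| ochre | 35 mM | 5 equiv | 1.1 equiv | 2 equiv | run made earlier |  |
| green | 35 mM | 2.5 equiv | 1.1 equiv | 2 equiv | run made earlier |  |
| grey | 35 mM | 10 equiv | 1.1 equiv | 2 equiv | run made earlier |  |
| violet | 35 mM | 5 equiv | 1.1 equiv | 4 equiv | run made earlier |  |
| spring | 35 mM | 5.00 equiv | 1.10 equiv | 2.00 equiv | everything together at the start | 40 min |
| dusk | 35 mM (fed, over 15 min) | 5.00 equiv | 1.10 equiv | 2.00 equiv | all else is in the flask from the start; the feed brings no volume worth counting | 40 min |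
| midnight | 35 mM | 5.00 equiv | 1.10 equiv | 2.00 equiv (in portions, 3, over 15 min) | first portion at the start, last at 15 min | 40 min |
| summer | 35 mM | 5.00 equiv | 1.10 equiv | 2.00 equiv (fed, over 15 min) | all else is in the flask from the start; the feed brings no volume worth counting | 40 min |

| run | time / min | target / % |
|---|---|---|
| ochre | 3.00 | 3 |
| ochre | 5.00 | 7 |
| ochre | 8.00 | 9 |
| ochre | 12.0 | 12 |
| ochre | 15.0 | 15 |
| ochre | 25.0 | 22 |
| ochre | 40.0 | 19 |
| green | 2.50 | 1 |
| green | 4.00 | 5 |
| green | 6.00 | 5 |
| green | 10.0 | 9 |
| green | 15.0 | 13 |
| green | 20.0 | 14 |
| green | 30.0 | 20 |
| grey | 1.50 | 0 |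
| grey | 5.00 | 4 |
| grey | 10.0 | 10 |
| grey | 15.0 | 15 |
| grey | 20.0 | 17 |
| grey | 25.0 | 21 |
| grey | 30.0 | 20 |
| violet | 3.00 | 5 |
| violet | 8.00 | 12 |
| violet | 15.0 | 23 |
| violet | 25.0 | 23 |
| violet | 30.0 | 21 |

(scatter of a reading: 2 percentage points)



* the best flask by amount of target, in percent of the starting material charged; "all alike" if 1.5 percentage points covers them all (spring / dusk / midnight / summer / all alike)
* amount of target at the end, in percent of the starting material charged, spring
* amount of target at the end, in percent of the starting material charged, dusk
* amount of target at the end, in percent of the starting material charged, midnight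
* amount of target at the end, in percent of the starting material charged, summer

Spring is ochre's recipe, and two of us read ochre differently. Its readings reach 22% at 25.0 min and stand at 19% at 40.0 min. A slow addition (starting material in dusk, third reagent in midnight and summer) puts the material in 7.50 min late on average, so we both treated those flasks as ochre's curve read at 32.5 min.

The first of us looked at the climb. Ochre made 15% in its first 15.0 min, so at that pace the lateness costs 7.5 percentage points. The late flasks then end near 11.5%, and the pump is a loss.

The second of us worked with what is left, not with what is made. A clock of 32.5 min is later than ochre's highest reading at 25.0 min, so a late flask sits on the falling side. The fade rate, the share of the target lost per minute on that side, is an apparent first-order constant. Read from those two ochre readings, with their scatter of 2 points in it, it is 0.00977 min⁻¹. Over the lateness the target keeps a fraction 0.929, so a late flask ends near 20.4%. That is 1.4 points above ochre's last reading, less than the margin of 1.5 points. But the two readings differ by 3 points, and a difference of two such readings scatters by 2.8 points, so this gain is a rough reading: it points to flasks lying close together, but it cannot be told from zero or from the margin.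

The forecast, by its own judgement, stands on the second side: “dosing the third reagent only delays things by a few minutes”. It gives spring 20%, dusk 21% (range 17% to 28%), midnight 20.5% and summer 20.5%, and its verdict is all alike.

Spring ends at 18.6%, dusk at 19.1%, midnight at 19.6% and summer at 19.4%, so the verdict is all alike: midnight stands 1.00 point above spring, less than 1.5 points.

    target ⇌ isomer of the product (K = 6.90, k = 0.00135 s⁻¹)
    third reagent + intermediate B → target (k = 0.0206 M⁻¹ s⁻¹)
    starting material + second reagent → side product (k = 0.0247 M⁻¹ s⁻¹)
    starting material + partner → intermediate A (k = 0.510 M⁻¹ s⁻¹)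
    second reagent + intermediate A → intermediate B (k = 0.0265 M⁻¹ s⁻¹)

The cost of lateness belongs to the climb, where ochre read 9% at 8.00 min and 15% at 15.0 min. Dusk at 40.0 min still holds 31.8% as intermediate A, 17.7% as intermediate B and 30.3% as isomer of the product. From spring's 18.6%, the fade rate gives a late flask 20.0%, and midnight reached 19.6%. Over a further 360 min the fade rate leaves a fraction 0.0297 of dusk's target, but dusk at 400 min holds 12.4%, a fraction 0.649.

(The data were computed for substances that don't exist, noise included.)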